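The decalin is made last, in one acid-triggered cascade from an open C7–C6–C5–C4–C3–C2–C1–C10–C9–C8 chain. Everything rests on C6 of ring B. At the ketone level it turns its two neighbours C5 and C7 into a 1,3-bis-nucleophile that matches the enone C10=C9–C8=O (β-carbon C10, carbonyl C8). The C19 hydroxyl on C4, γ to C6, holds C6 as a cyclic enol ether, so C5 closes ring A on C10 and C7 then closes ring B on C8. The precursor is a 2,7-dioxabicyclo[3.2.1]octane ketal that masks O2, O19 and C6 at once and carries the tetrasubstituted enone with the finished butenolide arm.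

Key step: step 10

Remark: labdane numbering is used for every compound (C1–C10 decalin carbons, C11–C16 side chain, C17 on C8, C18 and C19 on C4, C20 on C10). α is the face opposite to C20. The target is read as 2α,6α,19-trihydroxylabda-8,13-dien-15,16-olide with 5α-H and 10β-methyl.

Step 1
Reactants: 1 (R)-epichlorohydrin; 2 ethynyltrimethylsilane
Product: 3 (R)-1-chloro-5-(trimethylsilyl)pent-4-yn-2-ol
Conditions: 2, n-BuLi, THF, −78 °C; BF3·OEt2; then 1, −78 °C; H2O quench
Reagents that add atoms: none
Why: Yamaguchi–Hirao alkynylation: the BF3-activated epoxide is opened by the lithium acetylide at its unsubstituted carbon (the future C1) much faster than chloride is displaced, so the C2 carbinol centre is carried over untouched from 1.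

Step 2
Reactants: 3 (R)-1-chloro-5-(trimethylsilyl)pent-4-yn-2-ol; 4 propionic acid
Product: 7 (5S)-3-methyl-5-[3-(trimethylsilyl)prop-2-yn-1-yl]dihydrofuran-2(3H)-one as a mixture of C3 epimers, via alkynyl epoxide 5 (not isolated), via hydroxy acid 6 (not isolated)
Conditions: 4 (excess), LiN(i-Pr)2 (2 equiv per acid), THF, 0 °C; add 3, 0 to 45 °C; aq. HCl work-up; cat. TsOH, toluene, rt
Reagents that add atoms: none
Why: Alkylation of a carboxylic acid dianion by an epoxide followed by lactonisation: surplus dianion closes the chlorohydrin to 5, opens it at the terminal carbon to forge C3–C4 without touching C2, and acid work-up cyclises 6, the C4 epimer mixture being harmless because C4 is planarised again in step 3.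

Step 3
Reactants: 7 α-methyl lactone; 8 propargyl bromide
Product: 9 (3R,5S)-3-methyl-3-(prop-2-yn-1-yl)-5-[3-(trimethylsilyl)prop-2-yn-1-yl]dihydrofuran-2(3H)-one
Conditions: LiN(i-Pr)2, THF, −78 °C; then 8, DMPU, −78 to −30 °C
Reagents that add atoms: none
Why: Diastereoselective alkylation of a γ-substituted butyrolactone enolate: the reactive propargylic bromide approaches the planar enolate on the face anti to the C2 side chain, which sets the C4 quaternary centre with methyl cis and propargyl trans to that chain.

Step 4
Reactants: 9 quaternary lactone
Product: 10 (2R,4S)-2-methyl-2-(prop-2-yn-1-yl)-7-(trimethylsilyl)hept-6-yne-1,4-diol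
Conditions: LiAlH4, Et2O, 0 °C; aqueous NaOH work-up
Reagents that add atoms: none
Why: Hydride reduction of the lactone to the 1,4-diol (C19 OH and C2 OH), in which the isolated alkynes are inert at 0 °C and neither stereocentre is touched.

Step 5
Reactants: 10 alkynediol
Product: 11 (1R,3S,5S)-1,5-dimethyl-3-[3-(trimethylsilyl)prop-2-yn-1-yl]-2,7-dioxabicyclo[3.2.1]octane (ketal carbon = C6, ring oxygens = O2 and O19)
Conditions: (Ph3P)AuNTf2 (2 mol %), 4 Å sieves, CH2Cl2, rt
Reagents that add atoms: none
Why: Gold-catalysed double hydroalkoxylation of an alkyne (cycloisomerisation of an alkynediol to a bicyclic ketal): the primary C19 hydroxyl adds 5-exo-dig to the terminal alkyne, the C2 hydroxyl adds to the resulting enol ether, the silyl-capped internal alkyne is far less reactive, and the configuration of the new ketal carbon C6 is dictated by the bridged ring system.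

Step 6
Reactants: 11 silylalkyne ketal; 12 N-methoxy-N-methylacetamide
Product: 14 5-[1,5-dimethyl-2,7-dioxabicyclo[3.2.1]octan-3-yl]pent-3-yn-2-one (ketal configured as in 11), via lithium acetylide 13 (not isolated)
Conditions: MeLi·LiBr, THF, 0 °C to rt; then 12, −78 to 0 °C; H2O quench
Reagents that add atoms: none
Why: Desilylative lithiation (methyl attack on silicon releases acetylide 13) followed by Weinreb ketone synthesis, whose chelated tetrahedral adduct prevents over-addition and shields the base-sensitive ynone until work-up.

Step 7
Reactants: 14 ynone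
Product: 15 3-iodo-4-methyl-5-[1,5-dimethyl-2,7-dioxabicyclo[3.2.1]octan-3-yl]pent-3-en-2-one (E/Z mixture, ketal as in 11)
Conditions: CuI, MeLi (2 equiv), Et2O, 0 °C; add 14, THF, −78 °C; then I2, THF, −78 to 0 °C
Reagents that add atoms: methyllithium (used as LiCuMe2), [Li]C; iodine, II
Why: Conjugate addition of lithium dimethylcuprate to the ynone followed by iodinolysis of the alkenylcopper/allenolate places methyl C20 on C10 and iodine on C9, and the alkene geometry is of no consequence because it is lost in step 10.

Step 8
Reactants: 16 4-bromofuran-2(5H)-one; 17 tributyl(vinyl)stannane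
Product: 18 4-vinylfuran-2(5H)-one
Conditions: Pd(PPh3)4 (5 mol %), BHT, toluene, 90 °C
Reagents that add atoms: none
Why: Stille coupling of the vinylogous acyl bromide, whose C–Br bond adds readily to zerovalent palladium, with the vinylstannane under neutral conditions that spare the lactone.

Step 9
Reactants: 18 4-vinylfuran-2(5H)-one; 15 α-iodoenone
Product: 20 4-methyl-3-[2-(5-oxo-2,5-dihydrofuran-3-yl)ethyl]-5-[1,5-dimethyl-2,7-dioxabicyclo[3.2.1]octan-3-yl]pent-3-en-2-one (E/Z mixture, ketal as in 11), via alkylborane 19 (not isolated)
Conditions: 18, 9-BBN-H, THF, 0 °C to rt; then 15, PdCl2(dppf), AsPh3, Cs2CO3, DMF/H2O, rt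
Reagents that add atoms: none
Why: Anti-Markovnikov hydroboration of the terminal vinyl group followed by B-alkyl Suzuki–Miyaura coupling with the α-iodoenone forges C9–C11 under mild aqueous base that the ketal and the butenolide tolerate.

Step 10
Reactants: 20 ketal enone
Product: 23 2α,19-dihydroxy-6-oxolabda-7,13-dien-15,16-olide (5α-H, 9α-H, 10β-methyl), via dihydrofuran enol ether 21 (not isolated), via monocyclised enol ether 22 (not isolated)
Conditions: Tf2NH (0.2 equiv), CH2Cl2 saturated with water, 0 °C to rt; aq. NaHCO3
Reagents that add atoms: none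
Why: Tf2NH opens the ketal at O2 to the C19–O=C6 oxocarbenium ion, which loses H5 to give the endocyclic enol ether 21; C5 of 21 adds to C10 of the protonated enone (a tertiary hydroxyallyl cation), the new oxocarbenium ion loses a C7 proton to give 22, C7 then adds to the protonated C8 ketone, and loss of water from C8 followed by its return at C6 gives enone 23, an isomer of 20. The closest known reaction type is the acid-mediated intramolecular Michael addition/aldol condensation of a ketone enol ether with an enone (Robinson-type α,α'-annulation, with a Mukaiyama–Michael first stage). Ring A closes 6-(enolexo)-exo-trig through C5–C10 and ring B closes 6-(enolendo)-exo-trig through C7–C8. C10 is set in a chair transition state with the C2 hydroxyl equatorial, in which the small C20 methyl rather than the bulky C9 arm takes the axial site beside axial C19; C5 is set by the five-membered C19–O–C6 ring, which can only be cis-fused on C4–C5 and so leaves H5 on the α face trans to C20, and it remains an epimerisable centre of the favoured trans-decalone; C9 equilibrates through the dienol to the equatorial side chain and is erased in step 11. The step needs C5 rather than C7 to react first, and C–C bond formation to outrun loss of the C2 hydroxyl through the dienol of the enone. Only C5 reaches C10 through a six-membered ring (C7 would need an eight- or ten-membered one), every O-centred closure (return to 20, hemiketals, the hetero-Diels–Alder type ketal) is reversible in acid, and the two C–C bonds followed by dehydration are the only irreversible exit.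

Step 11
Reactants: 23 hydroxy enone
Product: 24 6β,19-epoxy-2α-hydroxy-6α-methoxylabda-8,13-dien-15,16-olide
Conditions: HC(OMe)3 (3 equiv), camphorsulfonic acid (0.1 equiv), CH2Cl2, rt; aq. NaHCO3
Reagents that add atoms: trimethyl orthoformate, COC(OC)OC
Why: Acid-catalysed ketalisation of an enone with double-bond migration: the C19 hydroxyl and one methoxy group take up C6, and equilibration through the dienol ether moves the alkene away from the ketal carbon into the more substituted C8=C9 position, which erases C9, while O19 can bind C6 only from the β face.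

Step 12
Reactants: 24 mixed ketal
Product: 26 2α,6α,19-trihydroxylabda-8,13-dien-15,16-olide (target), via β,γ-enone 25 (not isolated)
Conditions: 10% aq. oxalic acid on SiO2, CH2Cl2, 0 °C, filter and concentrate cold; then Me4NBH(OAc)3, MeCN/AcOH, −20 °C
Reagents that add atoms: water, O
Why: Kinetic hydrolysis of the mixed ketal with a weak acid (as for β,γ-unsaturated ketones released from enol ethers) followed by Evans–Saksena reduction: the C19 hydroxyl exchanges onto boron and delivers hydride to the β face of C6, which sets the equatorial 6α-alcohol, while undirected ketones and the butenolide are not reduced by this reagent.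

Compound list
1 | (R)-epichlorohydrin | ClC[C@H]1CO1 | starting material
2 | ethynyltrimethylsilane | C#C[Si](C)(C)C | starting material
3 | (R)-1-chloro-5-(trimethylsilyl)pent-4-yn-2-ol | C[Si](C)(C)C#CC[C@@H](O)CCl | intermediate
4 | propionic acid | CCC(=O)O | starting material
5 | (R)-trimethyl[3-(oxiran-2-yl)prop-1-yn-1-yl]silane | C[Si](C)(C)C#CC[C@@H]1CO1 | intermediate
6 | (4S)-4-hydroxy-2-methyl-7-(trimethylsilyl)hept-6-ynoic acid, C2 epimers | CC(C[C@H](O)CC#C[Si](C)(C)C)C(=O)O | intermediate
7 | (5S)-3-methyl-5-[3-(trimethylsilyl)prop-2-yn-1-yl]dihydrofuran-2(3H)-one, C3 epimers | CC1C[C@@H](CC#C[Si](C)(C)C)OC1=O | intermediate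
8 | propargyl bromide | BrCC#C | starting material
9 | (3R,5S)-3-methyl-3-(prop-2-yn-1-yl)-5-[3-(trimethylsilyl)prop-2-yn-1-yl]dihydrofuran-2(3H)-one | O=C1O[C@H](CC#C[Si](C)(C)C)C[C@@]1(C)CC#C | intermediate
10 | (2R,4S)-2-methyl-2-(prop-2-yn-1-yl)-7-(trimethylsilyl)hept-6-yne-1,4-diol | OC[C@](C)(CC#C)C[C@H](O)CC#C[Si](C)(C)C | intermediate
11 | (1R,3S,5S)-1,5-dimethyl-3-[3-(trimethylsilyl)prop-2-yn-1-yl]-2,7-dioxabicyclo[3.2.1]octane | C[C@@]12C[C@@](C)(CO1)C[C@@H](CC#C[Si](C)(C)C)O2 | intermediate
12 | N-methoxy-N-methylacetamide | CC(=O)N(C)OC | starting material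
13 | lithium acetylide of the desilylated ketal | C[C@@]12C[C@@](C)(CO1)C[C@@H](CC#C[Li])O2 | intermediate
14 | ketal ynone, 5-(bicyclic ketal-3-yl)pent-3-yn-2-one | C[C@@]12C[C@@](C)(CO1)C[C@@H](CC#CC(C)=O)O2 | intermediate
15 | ketal α-iodoenone, E/Z mixture | C[C@@]12C[C@@](C)(CO1)C[C@@H](CC(C)=C(I)C(C)=O)O2 | intermediate
16 | 4-bromofuran-2(5H)-one | O=C1C=C(Br)CO1 | starting material
17 | tributyl(vinyl)stannane | C=C[Sn](CCCC)(CCCC)CCCC | starting material
18 | 4-vinylfuran-2(5H)-one | C=CC1=CC(=O)OC1 | intermediate
19 | 4-[2-(9-borabicyclo[3.3.1]nonan-9-yl)ethyl]furan-2(5H)-one | O=C1C=C(CCB2C3CCCC2CCC3)CO1 | intermediate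
20 | ketal enone with butenolide arm, E/Z mixture (precursor of the key step) | C[C@@]12C[C@@](C)(CO1)C[C@@H](CC(C)=C(CCC3=CC(=O)OC3)C(C)=O)O2 | intermediate
21 | 5-methyl-2,3-dihydrofuran enol ether (C5=C6) with free C2 hydroxyl | CC1=C[C@@](C)(CO1)C[C@H](O)CC(C)=C(CCC2=CC(=O)OC2)C(C)=O | intermediate
22 | ring A closed, 2-methylenetetrahydrofuran (C6=C7) fused on C4–C5, C9 epimers | C=C1OC[C@@]2(C)C[C@H](O)C[C@](C)(C(CCC3=CC(=O)OC3)C(C)=O)[C@@H]12 | intermediate
23 | 2α,19-dihydroxy-6-oxolabda-7,13-dien-15,16-olide | CC1=CC(=O)[C@H]2[C@@](C)(CO)C[C@H](O)C[C@]2(C)[C@H]1CCC1=CC(=O)OC1 | intermediate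
24 | 6β,19-epoxy-2α-hydroxy-6α-methoxylabda-8,13-dien-15,16-olide | CC1=C(CCC2=CC(=O)OC2)[C@@]2(C)C[C@@H](O)C[C@]3(C)CO[C@](OC)(C1)[C@H]23 | intermediate
25 | 2α,19-dihydroxy-6-oxolabda-8,13-dien-15,16-olide | CC1=C(CCC2=CC(=O)OC2)[C@@]2(C)C[C@@H](O)C[C@](C)(CO)[C@@H]2C(=O)C1 | intermediate
26 | 2α,6α,19-trihydroxylabda-8,13-dien-15,16-olide (CNP0387838.1) | CC1=C(CCC2=CC(=O)OC2)[C@@]2(C)C[C@@H](O)C[C@](C)(CO)[C@@H]2[C@@H](O)C1 | target

Total steps: 12. Longest linear sequence: 11 (steps 1–7 and 9–12).

Steps most likely to fail

Step 10. Attack on the fully substituted C10 may be too slow. Acid-induced loss of the C2 hydroxyl through the dienol of the enone, or simple return to the ketal, would then win. The fallback replaces the cationic Michael addition by a pericyclic C5–C10 bond formation and makes the two bonds in two stages. It sets out from 20. Catalytic pyridinium p-toluenesulfonate equilibrates 20 with enol ether 21 in hot toluene in the presence of Eu(fod)3. The inverse-demand intramolecular hetero-Diels–Alder reaction of the oxadiene O=C8–C9=C10 with C5=C6 should then give the dihydropyran ketal F1. Aqueous HCl in THF opens F1 to the 1,5-diketone, which closes C7–C8 by aldol condensation, and the route is rejoined at 23.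

Step 12. The mild hydrolysis may be overtaken by re-conjugation of the alkene. Hydride delivery may also lose its facial bias if the boron-bound C19 alkoxide cannot reach C6, or if hemiketal formation withholds the ketone. The fallback leaves substrate direction for catalyst control. It sets out from 25, which is reduced in buffered aqueous isopropanol with an NADPH-dependent ketoreductase chosen from a panel for hydride delivery to the β face. It comes back at 26 without any new compound.

Step 11. Alkene migration may stop short or scatter towards the exocyclic C8=C17 position, and the C2 hydroxyl may be tied up by orthoester exchange. The fallback is anionic deconjugation. It sets out from 23, where excess KOt-Bu in t-BuOH/THF forms the thermodynamic C6–C9 dienolate. Inverse quench into cold aqueous AcOH protonates this dienolate kinetically at C7. A catalytic tertiary amine (DABCO) returns any deconjugated butenolide to conjugation. The route is rejoined at 25 without any new compound.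

Further compounds
F1 | step 10 | dihydropyran ketal: ring A fused to a 2H-pyran (O–C8=C9) and to the C19–O tetrahydrofuran, which share the ketal carbon C6 bearing methyl C7 | CC1=C(CCC2=CC(=O)OC2)[C@@]2(C)C[C@@H](O)C[C@]3(C)CO[C@](C)(O1)[C@H]23
F0 | step 12 | none | none
F0 | step 11 | none | none
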